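**Plan**

- Cuts (retrosynthesis): (1) the seven O–benzyl bonds; (2) the interflavanyl bond C4–C6′ between the upper flavan (benzo ring A, pyran ring C, catechol ring B; unprimed atoms) and the lower flavan (benzo ring D, pyran ring F, catechol ring E; primed atoms); (3) in the lower unit, together, the ring-F bond O1′–C8a′ and the ring-D bond C8′–O; (4) the two aryl–carbon bonds of the C3 chain, back to methyl (S)-glycidate and two aryl bromides.
- Feature used: ring D carries three neighbouring oxygens (O1′ on C8a′, OH on C8′, OH on C7′), so C8a′ and C8′ are treated as the two carbons of an aryne. The C7′ oxygen (as MOM ether) and a fluorine on C8a′ (helper, lost as LiF) place the aryne, the tethered C2′ alkoxide closes ring F on C8a′, and the carbanion left on C8′ is turned into the 8′-OH.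
- Forward order: C3 chain with C3′ and C2′ set (steps 1–6); ring F and the C8′ oxygen in one flask (step 7); O8′ benzylated and O7′ freed (steps 8, 9); ring C of the upper unit as a flavanone, then a flav-3-ene (steps 10–13); epoxide opening by the lower phenol makes C4–C6′ (step 14); hydrogenolysis (step 15).
- Stereochemistry: C3′ from the glycidate; C2′ by chelation-controlled ketone reduction (1,2-anti); C2 by ligand-controlled conjugate addition; C3 by epoxidation anti to the C2 aryl group; C4 by boron-mediated delivery of C6′ syn to the epoxide oxygen (3,4-cis).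

Key step: step 7

Remark: the target is read as a 2,3-trans-3,4-cis (2R,3S,4S) fisetinidol-type upper unit bonded through C4 to C6′ of a (2R,3S) mesquitol-type lower unit; the antipode of each chiral ligand or catalyst is chosen to give the configuration drawn.

**Route**

Step 1
Reactants: 1 4-bromo-3-fluorophenol
Product: 2 1-bromo-2-fluoro-4-(methoxymethoxy)benzene
Conditions: NaH, MOMCl, DMF, 0 °C → rt
Reagents that add atoms: chloromethyl methyl ether (MOMCl), COCCl
Why: Williamson-type O-alkylation of the sodium phenoxide; the MOM ether later directs the ring lithiation and is the one acid-labile ether of the route.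

Step 2
Reactants: 2 1-bromo-2-fluoro-4-(methoxymethoxy)benzene; 3 methyl (2S)-oxirane-2-carboxylate
Product: 5 methyl (2S)-3-[2-fluoro-4-(methoxymethoxy)phenyl]-2-hydroxypropanoate, via aryl Grignard reagent 4 (not isolated)
Conditions: Mg, THF, rt; then 3, CuBr·SMe2 (10 mol%), THF, −40 → 0 °C; aq. NH4Cl
Reagents that add atoms: none
Why: Copper-catalysed Grignard opening of the glycidic ester at its unsubstituted C3 (SN2 at CH2) leaves the C2 stereocentre of 3 untouched, so the future C3′–O centre is taken over with S configuration from the chiral pool.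

Step 3
Reactants: 5 methyl (2S)-3-[2-fluoro-4-(methoxymethoxy)phenyl]-2-hydroxypropanoate
Product: 6 methyl (2S)-2-(benzyloxy)-3-[2-fluoro-4-(methoxymethoxy)phenyl]propanoate
Conditions: BnBr, Ag2O, CH2Cl2, rt, dark
Reagents that add atoms: benzyl bromide, BrCc1ccccc1
Why: Ag2O-promoted benzylation is a neutral Williamson variant that does not enolise the α-hydroxy ester, so the stereocentre is kept.

Step 4
Reactants: 6 methyl (2S)-2-(benzyloxy)-3-[2-fluoro-4-(methoxymethoxy)phenyl]propanoate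
Product: 7 (2S)-2-(benzyloxy)-3-[2-fluoro-4-(methoxymethoxy)phenyl]-N-methoxy-N-methylpropanamide
Conditions: MeNHOMe·HCl, i-PrMgCl, THF, −20 → 0 °C; aq. NH4Cl
Reagents that add atoms: N,O-dimethylhydroxylamine hydrochloride, Cl.CNOC
Why: Weinreb amide formation by attack of the chloromagnesium amide of MeNHOMe on the ester at low temperature, which leaves the α-alkoxy centre intact.

Step 5
Reactants: 7 (2S)-2-(benzyloxy)-3-[2-fluoro-4-(methoxymethoxy)phenyl]-N-methoxy-N-methylpropanamide; 8 1,2-bis(benzyloxy)-4-bromobenzene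
Product: 10 (2S)-2-(benzyloxy)-1-[3,4-bis(benzyloxy)phenyl]-3-[2-fluoro-4-(methoxymethoxy)phenyl]propan-1-one, via aryl Grignard reagent 9 (not isolated)
Conditions: 8, Mg, THF, rt; then 7, THF, 0 °C; aq. NH4Cl
Reagents that add atoms: none
Why: Grignard addition to a Weinreb amide stops at the magnesium-chelated tetrahedral intermediate, so the aryl ketone forms without over-addition or epimerisation.

Step 6
Reactants: 10 (2S)-2-(benzyloxy)-1-[3,4-bis(benzyloxy)phenyl]-3-[2-fluoro-4-(methoxymethoxy)phenyl]propan-1-one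
Product: 11 (1R,2S)-2-(benzyloxy)-1-[3,4-bis(benzyloxy)phenyl]-3-[2-fluoro-4-(methoxymethoxy)phenyl]propan-1-ol
Conditions: Zn(BH4)2, Et2O, −78 → −20 °C; H2O
Reagents that add atoms: none
Why: Chelation-controlled reduction: zinc bridges the carbonyl and α-benzyloxy oxygens and hydride enters anti to the CH2Ar group of the chelate, which sets C1 (future C2′) as R, anti to C2.

Step 7
Reactants: 11 (1R,2S)-2-(benzyloxy)-1-[3,4-bis(benzyloxy)phenyl]-3-[2-fluoro-4-(methoxymethoxy)phenyl]propan-1-ol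
Product: 16 (2R,3S)-3-(benzyloxy)-2-[3,4-bis(benzyloxy)phenyl]-7-(methoxymethoxy)-3,4-dihydro-2H-chromen-8-ol, via dilithio species 12 (not isolated), via aryne alkoxide 13 (not isolated), via 8-lithiochromane 14 (not isolated), via trimethoxyborate 15 (not isolated)
Conditions: n-BuLi (2.05 equiv), THF, −78 °C; warm to −20 °C; re-cool to −78 °C, B(OMe)3; then 30% H2O2, aq. NaOH, 0 °C → rt
Reagents that add atoms: hydrogen peroxide, OO
Why: Proposed new method: n-BuLi first makes the lithium alkoxide and then lithiates the one ring-D C–H that lies between F and OMOM (future C8′); on warming LiF is lost to give the C8a′≡C8′ aryne 13, the tethered C2′ alkoxide adds to C8a′, and the carbanion that appears on C8′ (14, an aryllithium held between two ether oxygens) is borylated and oxidised to the phenol. The closest known reaction types are the ring closure of tethered alkoxides onto arynes made from haloarenes with strong base (a known entry to chromans and dihydrobenzofurans) and the lithiation–borylation–oxidation of aryllithiums; new is their union on one aryne, so that its two carbons take up the two ring-D oxygens in one flask. Ring F closes in the 6-exo-dig mode, the attacked aryne carbon lying in the new ring and its partner C8′ outside it. No stereocentre is formed: the C2′–O and C3′–O bonds are never broken, so the (1R,2S) array of 11 becomes the (2R,3S) array of 16. Site selectivity is secured by the substrate at each stage: F and OMOM together single out C8′–H for lithiation, F is the only leaving group, and only C8a′ is within reach of the three-atom tether, which is also the electronically preferred end of a 3-alkoxyaryne (attack distal to the 7′-oxygen). Chemoselectivity for the six-membered ring rests on the benzyl ether on O3′, which leaves the C2′ alkoxide as the only anionic oxygen.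

Step 8
Reactants: 16 (2R,3S)-3-(benzyloxy)-2-[3,4-bis(benzyloxy)phenyl]-7-(methoxymethoxy)-3,4-dihydro-2H-chromen-8-ol
Product: 17 (2R,3S)-3,8-bis(benzyloxy)-2-[3,4-bis(benzyloxy)phenyl]-7-(methoxymethoxy)-3,4-dihydro-2H-chromene
Conditions: BnBr, K2CO3, DMF, rt
Reagents that add atoms: benzyl bromide, BrCc1ccccc1
Why: Williamson benzylation of the free 8-phenol, so that O8′ is masked like every other oxygen except O7′.

Step 9
Reactants: 17 (2R,3S)-3,8-bis(benzyloxy)-2-[3,4-bis(benzyloxy)phenyl]-7-(methoxymethoxy)-3,4-dihydro-2H-chromene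
Product: 18 (2R,3S)-3,8-bis(benzyloxy)-2-[3,4-bis(benzyloxy)phenyl]-3,4-dihydro-2H-chromen-7-ol
Conditions: conc. HCl (cat.), MeOH/THF, 50 °C
Reagents that add atoms: none
Why: Acid-catalysed acetal exchange removes the MOM group only, exposing the 7-OH whose sole free ortho carbon is C6.

Step 10
Reactants: 19 7-hydroxy-4H-chromen-4-one
Product: 20 7-(benzyloxy)-4H-chromen-4-one
Conditions: BnBr, K2CO3, DMF, rt
Reagents that add atoms: benzyl bromide, BrCc1ccccc1
Why: Williamson benzylation of the phenol.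

Step 11
Reactants: 20 7-(benzyloxy)-4H-chromen-4-one; 21 [3,4-bis(benzyloxy)phenyl]boronic acid
Product: 22 (2S)-7-(benzyloxy)-2-[3,4-bis(benzyloxy)phenyl]-2,3-dihydro-4H-chromen-4-one
Conditions: Pd(OCOCF3)2 (5 mol%), t-BuPyOX (6 mol%; antipode that gives 2S), NH4PF6, H2O, ClCH2CH2Cl, 60 °C
Reagents that add atoms: none
Why: Ligand-controlled asymmetric conjugate addition of an arylpalladium species (from transmetalation of the boronic acid) to the chromone C2=C3 bond, followed by protonolysis of the palladium enolate, sets C2 as S.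

Step 12
Reactants: 22 (2S)-7-(benzyloxy)-2-[3,4-bis(benzyloxy)phenyl]-2,3-dihydro-4H-chromen-4-one
Product: 23 (2S,4S)-7-(benzyloxy)-2-[3,4-bis(benzyloxy)phenyl]-3,4-dihydro-2H-chromen-4-ol
Conditions: NaBH4, MeOH/THF, 0 °C
Reagents that add atoms: none
Why: Hydride reduction of the C4 ketone from the less hindered face should give the 2,4-cis alcohol; the C4 configuration is of no consequence because it is removed in step 13.

Step 13
Reactants: 23 (2S,4S)-7-(benzyloxy)-2-[3,4-bis(benzyloxy)phenyl]-3,4-dihydro-2H-chromen-4-ol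
Product: 24 (2S)-7-(benzyloxy)-2-[3,4-bis(benzyloxy)phenyl]-2H-chromene
Conditions: Burgess reagent, toluene, 50 °C
Reagents that add atoms: none
Why: Burgess dehydration (sulfamate ester formation, then syn elimination or loss of the 7-alkoxy-stabilised benzylic sulfamate and deprotonation at C3) gives the flav-3-ene under non-acidic conditions that do not touch C2.

Step 14
Reactants: 24 (2S)-7-(benzyloxy)-2-[3,4-bis(benzyloxy)phenyl]-2H-chromene; 18 (2R,3S)-3,8-bis(benzyloxy)-2-[3,4-bis(benzyloxy)phenyl]-3,4-dihydro-2H-chromen-7-ol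
Product: 27 (2R,3S,4S)-7-(benzyloxy)-2-[3,4-bis(benzyloxy)phenyl]-4-{(2R,3S)-3,8-bis(benzyloxy)-2-[3,4-bis(benzyloxy)phenyl]-7-hydroxy-3,4-dihydro-2H-chromen-6-yl}-3,4-dihydro-2H-chromen-3-ol, via epoxide 25 (not isolated), via triaryl borate 26 (not isolated)
Conditions: (a) 24, DMDO, acetone/CH2Cl2, −40 °C, volatiles removed cold; (b) 18 (3 equiv), BH3·SMe2 (1 equiv), CH2Cl2, rt → 40 °C; (c) epoxide added to the borate, CH2Cl2, −40 °C → rt; aq. NaHCO3 (surplus 18 recovered)
Reagents that add atoms: dimethyldioxirane (DMDO), CC1(C)OO1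
Why: Dimethyldioxirane epoxidises the C3=C4 bond anti to the C2 aryl group, and the borate then binds the epoxide oxygen, the C4–O bond ionises toward the benzylic cation stabilised by the 7-benzyloxy group, and C6′ of a boron-bound aryloxy group (its only free ortho carbon) is delivered to C4 on the face of the departing oxygen (aryl borate syn-opening of an aryl epoxide with ortho C-alkylation, a Friedel–Crafts-type reaction), which sets C3 as S and C4 as S (3,4-cis).

Step 15
Reactants: 27 (2R,3S,4S)-7-(benzyloxy)-2-[3,4-bis(benzyloxy)phenyl]-4-{(2R,3S)-3,8-bis(benzyloxy)-2-[3,4-bis(benzyloxy)phenyl]-7-hydroxy-3,4-dihydro-2H-chromen-6-yl}-3,4-dihydro-2H-chromen-3-ol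
Product: 28 (2R,3S,4S)-2-(3,4-dihydroxyphenyl)-4-[(2R,3S)-2-(3,4-dihydroxyphenyl)-3,7,8-trihydroxy-3,4-dihydro-2H-chromen-6-yl]-3,4-dihydro-2H-chromene-3,7-diol
Conditions: H2 (1 atm), Pd(OH)2/C, THF/MeOH, rt
Reagents that add atoms: none
Why: Hydrogenolysis of the seven benzyl ethers over palladium should release the target without touching the stereocentres.

**Compound list**

1 | 4-bromo-3-fluorophenol | Oc1ccc(Br)c(F)c1 | starting material
2 | 1-bromo-2-fluoro-4-(methoxymethoxy)benzene | COCOc1ccc(Br)c(F)c1 | intermediate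
3 | methyl (2S)-oxirane-2-carboxylate (methyl (S)-glycidate) | COC(=O)[C@@H]1CO1 | starting material
4 | [2-fluoro-4-(methoxymethoxy)phenyl]magnesium bromide | COCOc1ccc([Mg]Br)c(F)c1 | intermediate
5 | methyl (2S)-3-[2-fluoro-4-(methoxymethoxy)phenyl]-2-hydroxypropanoate | COC(=O)[C@@H](O)Cc1ccc(OCOC)cc1F | intermediate
6 | methyl (2S)-2-(benzyloxy)-3-[2-fluoro-4-(methoxymethoxy)phenyl]propanoate | COC(=O)[C@@H](OCc1ccccc1)Cc1ccc(OCOC)cc1F | intermediate
7 | (2S)-2-(benzyloxy)-3-[2-fluoro-4-(methoxymethoxy)phenyl]-N-methoxy-N-methylpropanamide | CON(C)C(=O)[C@@H](OCc1ccccc1)Cc1ccc(OCOC)cc1F | intermediate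
8 | 1,2-bis(benzyloxy)-4-bromobenzene | Brc1ccc(OCc2ccccc2)c(OCc2ccccc2)c1 | starting material
9 | [3,4-bis(benzyloxy)phenyl]magnesium bromide | Br[Mg]c1ccc(OCc2ccccc2)c(OCc2ccccc2)c1 | intermediate
10 | (2S)-2-(benzyloxy)-1-[3,4-bis(benzyloxy)phenyl]-3-[2-fluoro-4-(methoxymethoxy)phenyl]propan-1-one | O=C(c1ccc(OCc2ccccc2)c(OCc2ccccc2)c1)[C@@H](OCc1ccccc1)Cc1ccc(OCOC)cc1F | intermediate
11 | (1R,2S)-2-(benzyloxy)-1-[3,4-bis(benzyloxy)phenyl]-3-[2-fluoro-4-(methoxymethoxy)phenyl]propan-1-ol | O[C@H](c1ccc(OCc2ccccc2)c(OCc2ccccc2)c1)[C@@H](OCc1ccccc1)Cc1ccc(OCOC)cc1F | intermediate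
12 | lithium (1R,2S)-2-(benzyloxy)-1-[3,4-bis(benzyloxy)phenyl]-3-[2-fluoro-3-lithio-4-(methoxymethoxy)phenyl]propan-1-olate | [Li]O[C@H](c1ccc(OCc2ccccc2)c(OCc2ccccc2)c1)[C@@H](OCc1ccccc1)Cc1ccc(OCOC)c([Li])c1F | intermediate
13 | lithium (1R,2S)-2-(benzyloxy)-1-[3,4-bis(benzyloxy)phenyl]-3-[2,3-didehydro-4-(methoxymethoxy)phenyl]propan-1-olate (aryne) | [Li]O[C@H](c1ccc(OCc2ccccc2)c(OCc2ccccc2)c1)[C@@H](OCc1ccccc1)CC1=CC=C(OCOC)C#C1 | intermediate
14 | (2R,3S)-3-(benzyloxy)-2-[3,4-bis(benzyloxy)phenyl]-8-lithio-7-(methoxymethoxy)-3,4-dihydro-2H-chromene | [Li]c1c(OCOC)ccc2c1O[C@H](c1ccc(OCc3ccccc3)c(OCc3ccccc3)c1)[C@@H](OCc1ccccc1)C2 | intermediate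
15 | lithium [(2R,3S)-3-(benzyloxy)-2-[3,4-bis(benzyloxy)phenyl]-7-(methoxymethoxy)-3,4-dihydro-2H-chromen-8-yl]trimethoxyborate | [Li+].CO[B-](OC)(OC)c1c(OCOC)ccc2c1O[C@H](c1ccc(OCc3ccccc3)c(OCc3ccccc3)c1)[C@@H](OCc1ccccc1)C2 | intermediate
16 | (2R,3S)-3-(benzyloxy)-2-[3,4-bis(benzyloxy)phenyl]-7-(methoxymethoxy)-3,4-dihydro-2H-chromen-8-ol | COCOc1ccc2c(c1O)O[C@H](c1ccc(OCc3ccccc3)c(OCc3ccccc3)c1)[C@@H](OCc1ccccc1)C2 | intermediate
17 | (2R,3S)-3,8-bis(benzyloxy)-2-[3,4-bis(benzyloxy)phenyl]-7-(methoxymethoxy)-3,4-dihydro-2H-chromene | COCOc1ccc2c(c1OCc3ccccc3)O[C@H](c1ccc(OCc3ccccc3)c(OCc3ccccc3)c1)[C@@H](OCc1ccccc1)C2 | intermediate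
18 | (2R,3S)-3,8-bis(benzyloxy)-2-[3,4-bis(benzyloxy)phenyl]-3,4-dihydro-2H-chromen-7-ol | Oc1ccc2c(c1OCc3ccccc3)O[C@H](c1ccc(OCc3ccccc3)c(OCc3ccccc3)c1)[C@@H](OCc1ccccc1)C2 | intermediate
19 | 7-hydroxy-4H-chromen-4-one | O=c1ccoc2cc(O)ccc12 | starting material
20 | 7-(benzyloxy)-4H-chromen-4-one | O=c1ccoc2cc(OCc3ccccc3)ccc12 | intermediate
21 | [3,4-bis(benzyloxy)phenyl]boronic acid | OB(O)c1ccc(OCc2ccccc2)c(OCc2ccccc2)c1 | starting material
22 | (2S)-7-(benzyloxy)-2-[3,4-bis(benzyloxy)phenyl]-2,3-dihydro-4H-chromen-4-one | c1ccccc1COc1ccc2c(c1)O[C@H](c1ccc(OCc3ccccc3)c(OCc3ccccc3)c1)CC2=O | intermediate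
23 | (2S,4S)-7-(benzyloxy)-2-[3,4-bis(benzyloxy)phenyl]-3,4-dihydro-2H-chromen-4-ol (2,4-cis) | c1ccccc1COc1ccc2c(c1)O[C@H](c1ccc(OCc3ccccc3)c(OCc3ccccc3)c1)C[C@@H]2O | intermediate
24 | (2S)-7-(benzyloxy)-2-[3,4-bis(benzyloxy)phenyl]-2H-chromene | c1ccccc1COc1ccc2c(c1)O[C@H](c1ccc(OCc3ccccc3)c(OCc3ccccc3)c1)C=C2 | intermediate
25 | (2R,3S,4S)-7-(benzyloxy)-2-[3,4-bis(benzyloxy)phenyl]-3,4-epoxy-3,4-dihydro-2H-chromene (epoxide oxygen trans to the 2-aryl group) | c1ccccc1COc1ccc2c(c1)O[C@H](c1ccc(OCc3ccccc3)c(OCc3ccccc3)c1)[C@H]3O[C@@H]23 | intermediate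
26 | tris{(2R,3S)-3,8-bis(benzyloxy)-2-[3,4-bis(benzyloxy)phenyl]-3,4-dihydro-2H-chromen-7-yl} borate | B(Oc1ccc2c(c1OCc3ccccc3)O[C@H](c1ccc(OCc3ccccc3)c(OCc3ccccc3)c1)[C@@H](OCc1ccccc1)C2)(Oc1ccc2c(c1OCc3ccccc3)O[C@H](c1ccc(OCc3ccccc3)c(OCc3ccccc3)c1)[C@@H](OCc1ccccc1)C2)Oc1ccc2c(c1OCc3ccccc3)O[C@H](c1ccc(OCc3ccccc3)c(OCc3ccccc3)c1)[C@@H](OCc1ccccc1)C2 | intermediate
27 | (2R,3S,4S)-7-(benzyloxy)-2-[3,4-bis(benzyloxy)phenyl]-4-{(2R,3S)-3,8-bis(benzyloxy)-2-[3,4-bis(benzyloxy)phenyl]-7-hydroxy-3,4-dihydro-2H-chromen-6-yl}-3,4-dihydro-2H-chromen-3-ol | c1ccccc1COc1ccc2c(c1)O[C@H](c1ccc(OCc3ccccc3)c(OCc3ccccc3)c1)[C@@H](O)[C@H]2c1cc2c(c(OCc3ccccc3)c1O)O[C@H](c1ccc(OCc3ccccc3)c(OCc3ccccc3)c1)[C@@H](OCc1ccccc1)C2 | intermediate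
28 | (2R,3S,4S)-2-(3,4-dihydroxyphenyl)-4-[(2R,3S)-2-(3,4-dihydroxyphenyl)-3,7,8-trihydroxy-3,4-dihydro-2H-chromen-6-yl]-3,4-dihydro-2H-chromene-3,7-diol | Oc1ccc2c(c1)O[C@H](c1ccc(O)c(O)c1)[C@@H](O)[C@H]2c1cc2c(c(O)c1O)O[C@H](c1ccc(O)c(O)c1)[C@@H](O)C2 | target

**Totals and risks**

Total step count: 15. Longest linear sequence: 11 steps (steps 1–9, 14, 15).

Steps most likely to fail:

Step 7 (labelled step). The aryne may be captured by aryllithium 12 or by unconsumed n-BuLi before the alkoxide closes the ring. A proton may pass from C2′–H to the C8′ carbanion of 14, followed by β-elimination of benzyl oxide. A benzylic ether CH2 may be lithiated and rearrange. The fallback uses known chemistry only, sets out from 11 and returns at 16. Compound 11 is lithiated as before at −78 °C and the aryllithium is quenched cold with DMF, before any fluoride is lost, to give 3-[(2S,3R)-2-(benzyloxy)-3-[3,4-bis(benzyloxy)phenyl]-3-hydroxypropyl]-2-fluoro-6-(methoxymethoxy)benzaldehyde F1. The formyl group ortho to fluorine then allows an ordinary addition–elimination ring closure by the alkoxide (KOt-Bu, THF, 0 °C) to (2R,3S)-3-(benzyloxy)-2-[3,4-bis(benzyloxy)phenyl]-7-(methoxymethoxy)-3,4-dihydro-2H-chromene-8-carbaldehyde F2. Baeyer–Villiger oxidation of this electron-rich aldehyde (mCPBA, CH2Cl2) gives (2R,3S)-3-(benzyloxy)-2-[3,4-bis(benzyloxy)phenyl]-7-(methoxymethoxy)-3,4-dihydro-2H-chromen-8-yl formate F3, and methanolysis (K2CO3, MeOH) gives phenol 16.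

Step 14. The epoxide may rearrange under Lewis acid to the flavan-3-one by a 1,2-hydride shift. The phenol may be alkylated on oxygen instead of carbon. Facial control may be lost if the benzylic cation escapes the borate and is attacked anti. The fallback sets out from 24 and returns at 27. Dihydroxylation anti to the 2-aryl group (OsO4 cat., NMO, acetone/H2O) gives (2R,3S,4S)-7-(benzyloxy)-2-[3,4-bis(benzyloxy)phenyl]-3,4-dihydro-2H-chromene-3,4-diol F4. Ionisation of its 4-OH (BF3·OEt2, CH2Cl2, −78 °C) in the presence of 18 is the classical flavan-3,4-diol/phenol condensation. It should give both C4 epimers, 27 and (2R,3S,4R)-7-(benzyloxy)-2-[3,4-bis(benzyloxy)phenyl]-4-{(2R,3S)-3,8-bis(benzyloxy)-2-[3,4-bis(benzyloxy)phenyl]-7-hydroxy-3,4-dihydro-2H-chromen-6-yl}-3,4-dihydro-2H-chromen-3-ol F5, with the unwanted 3,4-trans epimer F5 expected to predominate; the two are separated by chromatography.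

Step 11. Protodeboronation of the electron-rich boronic acid may outrun transmetalation. The electron-rich chromone may convert slowly. Enantiopurity may erode by reversible ring opening (retro-oxa-Michael). The fallback sets out from 20 (with 21) and returns at 23. An achiral conjugate addition (Pd(OCOCF3)2, 2,2′-bipyridine, aqueous ClCH2CH2Cl) gives racemic 7-(benzyloxy)-2-[3,4-bis(benzyloxy)phenyl]-2,3-dihydro-4H-chromen-4-one F6. Asymmetric transfer hydrogenation run as a kinetic resolution (RuCl(p-cymene)[(S,S)-TsDPEN], HCO2H/Et3N; antipode that reduces the 2S ketone) should reduce the 2S enantiomer to the cis alcohol 23 and leave (2R)-7-(benzyloxy)-2-[3,4-bis(benzyloxy)phenyl]-2,3-dihydro-4H-chromen-4-one F7, which is separated.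

Further compounds
F1 | step 7 | 3-[(2S,3R)-2-(benzyloxy)-3-[3,4-bis(benzyloxy)phenyl]-3-hydroxypropyl]-2-fluoro-6-(methoxymethoxy)benzaldehyde | O[C@H](c1ccc(OCc2ccccc2)c(OCc2ccccc2)c1)[C@@H](OCc1ccccc1)Cc1ccc(OCOC)c(C=O)c1F
F2 | step 7 | (2R,3S)-3-(benzyloxy)-2-[3,4-bis(benzyloxy)phenyl]-7-(methoxymethoxy)-3,4-dihydro-2H-chromene-8-carbaldehyde | COCOc1ccc2c(c1C=O)O[C@H](c1ccc(OCc3ccccc3)c(OCc3ccccc3)c1)[C@@H](OCc1ccccc1)C2
F3 | step 7 | (2R,3S)-3-(benzyloxy)-2-[3,4-bis(benzyloxy)phenyl]-7-(methoxymethoxy)-3,4-dihydro-2H-chromen-8-yl formate | COCOc1ccc2c(c1OC=O)O[C@H](c1ccc(OCc3ccccc3)c(OCc3ccccc3)c1)[C@@H](OCc1ccccc1)C2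
F4 | step 14 | (2R,3S,4S)-7-(benzyloxy)-2-[3,4-bis(benzyloxy)phenyl]-3,4-dihydro-2H-chromene-3,4-diol | c1ccccc1COc1ccc2c(c1)O[C@H](c1ccc(OCc3ccccc3)c(OCc3ccccc3)c1)[C@@H](O)[C@H]2O
F5 | step 14 | (2R,3S,4R)-7-(benzyloxy)-2-[3,4-bis(benzyloxy)phenyl]-4-{(2R,3S)-3,8-bis(benzyloxy)-2-[3,4-bis(benzyloxy)phenyl]-7-hydroxy-3,4-dihydro-2H-chromen-6-yl}-3,4-dihydro-2H-chromen-3-ol | c1ccccc1COc1ccc2c(c1)O[C@H](c1ccc(OCc3ccccc3)c(OCc3ccccc3)c1)[C@@H](O)[C@@H]2c1cc2c(c(OCc3ccccc3)c1O)O[C@H](c1ccc(OCc3ccccc3)c(OCc3ccccc3)c1)[C@@H](OCc1ccccc1)C2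
F6 | step 11 | racemic 7-(benzyloxy)-2-[3,4-bis(benzyloxy)phenyl]-2,3-dihydro-4H-chromen-4-one | c1ccccc1COc1ccc2c(c1)OC(c1ccc(OCc3ccccc3)c(OCc3ccccc3)c1)CC2=O
F7 | step 11 | (2R)-7-(benzyloxy)-2-[3,4-bis(benzyloxy)phenyl]-2,3-dihydro-4H-chromen-4-one | c1ccccc1COc1ccc2c(c1)O[C@@H](c1ccc(OCc3ccccc3)c(OCc3ccccc3)c1)CC2=O
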